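The γ-butyrolactone ring (O1, C2–C5) carries its two arms on neighbouring carbons. β-Carbon C4 holds benzylic C7, and α-carbon C3 holds carbinol carbon C7'. The plan cuts C4–C7 and C3–C7' together, exploiting this α,β-relationship to the C2 carbonyl. In one flask a lithiated benzylvanillin dithiane (a masked C7 benzyl anion) adds 1,4 to an enantiopure butenolide whose C5 bears a menthyloxy group. The enolate, moved from lithium to zirconium, then captures benzylvanillin. Two C–C bonds and the C3, C4 and C7' stereocentres arise, and no ring is closed. C5 enters as a masked aldehyde and is finally reduced to the ring CH2 as menthol departs.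

Key step: step 4

Remark: ring atoms are labelled O1, C2 (carbonyl), C3, C4, C5 throughout; C7 is the benzylic carbon on C4 and C7' the one on C3. In these labels the target is (3S,4R,7'S), a 3,4-trans lactone whose C4/OH relationship along C2–C3–C7'–aryl is syn.

Step 1
Reactants: 1 furfural
Product: 3 5-hydroxyfuran-2(5H)-one (racemic hemiacetal), via furan endoperoxide 2 (not isolated)
Conditions: O2, hν (visible), methylene blue (C16H18ClN3S, cat.), MeOH, 20 °C
Reagents that add atoms: dioxygen, O=O
Why: Dye-sensitised singlet-oxygen [4+2] cycloaddition to the furan (furan photo-oxygenation) gives endoperoxide 2, which methanol cleaves at the formyl group to the hydroxybutenolide and methyl formate; C5 of 3 is a labile hemiacetal centre, so nothing stereochemical has to be controlled.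

Step 2
Reactants: 3 5-hydroxyfuran-2(5H)-one; 4 (−)-menthol
Product: 6 (5R)-5-[(1R,2S,5R)-menthyloxy]furan-2(5H)-one, via C5-epimeric menthyl acetals 5 (not isolated)
Conditions: camphor-10-sulfonic acid (cat.), toluene, reflux, Dean–Stark; crystallise from petroleum ether, −20 °C; liquors re-equilibrated with the same acid and recrystallised
Reagents that add atoms: none
Why: Acid-catalysed acetalisation of the pseudo-acid 3 through its cyclic oxocarbenium ion gives both C5 epimers 5, of which the 5R epimer crystallises while acid re-equilibrates the liquors, so C5 is set by crystallisation-driven resolution against the three fixed menthyl centres.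

Step 3
Reactants: 7 4-(benzyloxy)-3-methoxybenzaldehyde; 8 propane-1,3-dithiol
Product: 9 2-[4-(benzyloxy)-3-methoxyphenyl]-1,3-dithiane
Conditions: BF3·OEt2 (0.2 equiv), CH2Cl2, 0 °C → rt
Reagents that add atoms: none
Why: Lewis-acid-catalysed dithioacetalisation of an aromatic aldehyde is a robust reaction that leaves aryl methyl and benzyl ethers alone and creates no stereocentre.

Step 4
Reactants: 9 2-[4-(benzyloxy)-3-methoxyphenyl]-1,3-dithiane; 6 (5R)-5-[(1R,2S,5R)-menthyloxy]furan-2(5H)-one; 7 4-(benzyloxy)-3-methoxybenzaldehyde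
Product: 14 (3S,4R,5R)-3-{(S)-[4-(benzyloxy)-3-methoxyphenyl](hydroxy)methyl}-4-{2-[4-(benzyloxy)-3-methoxyphenyl]-1,3-dithian-2-yl}-5-[(1R,2S,5R)-menthyloxy]dihydrofuran-2(3H)-one, via 2-lithiodithiane 10 (not isolated), via lithium enolate 11 (not isolated), via chlorozirconocene enolate 12 (not isolated), via chlorozirconocene aldolate 13 (not isolated)
Conditions: 9, n-BuLi (1.0 equiv), THF, −78 → −30 °C, recool; 6 (1.05 equiv), THF, −78 °C; Cp2ZrCl2 (1.1 equiv), THF, −78 → −50 °C, recool; 7 (1.1 equiv), THF, −78 °C; sat. aq NH4Cl at −78 °C, then rt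
Reagents that add atoms: none
Why: n-BuLi removes the dithiane C2–H of 9 (Corey–Seebach umpolung); the soft, sulfur- and aryl-stabilised carbanion 10 adds 1,4 to 6 to form C4–C7 and lithium enolate 11, Cp2ZrCl2 replaces lithium by the chlorozirconocene unit (12, tetravalent zirconium), and 12 adds to aldehyde 7 to form C3–C7' as aldolate 13, which is protonated cold. The closest known chemistry is the tandem Michael addition–aldol of 2-lithio-2-aryl-1,3-dithianes on butenolides and 5-alkoxybutenolides, joined here to the syn-selective aldol of zirconocene enolates made from lithium enolates. No ring is closed; the lactone ring of 6 is carried through intact. C4 (R) is set by attack anti to the C5 menthyloxy group, C3 (S) by approach of the aldehyde to the enolate face opposite the very large dithianyl group (3,4-trans), and C7' (S) by the metal: the ring-locked E(O) enolate would favour the anti carbinol through a lithium Zimmerman–Traxler chair, whereas the Cp ligands on zirconium disfavour that chair and give syn aldols from either enolate geometry. The step needs 1,4- over 1,2-addition (secured by the delocalised anion in THF at −78 °C), full consumption of 10 before 7 is added (one equivalent of base, slight excess of 6) and no aldolate equilibration (strong Zr–O bond, quench at −78 °C). C7' remains the least secure centre.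

Step 5
Reactants: 14 the three-component adduct
Product: 15 (3S,4R,5R)-4-[4-(benzyloxy)-3-methoxybenzyl]-3-{(S)-[4-(benzyloxy)-3-methoxyphenyl](hydroxy)methyl}-5-[(1R,2S,5R)-menthyloxy]dihydrofuran-2(3H)-one
Conditions: NiCl2·6H2O (10 equiv), NaBH4 (30 equiv, portionwise), MeOH–THF, 0 °C → rt (Ni2B formed in situ)
Reagents that add atoms: none
Why: Reductive desulfurisation by Ni2B made in situ cleaves both benzylic C–S bonds at C7 to leave the CH2 group, is milder than Raney Ni towards aryl benzyl ethers and the C7' carbinol, should be over before borohydride attacks the lactone at this temperature, and touches none of the C3, C4, C5 and C7' centres.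

Step 6
Reactants: 15 the desulfurised menthyloxy lactone
Product: 18 (3S,4R)-4-[4-(benzyloxy)-3-methoxybenzyl]-3-{(S)-[4-(benzyloxy)-3-methoxyphenyl](hydroxy)methyl}dihydrofuran-2(3H)-one, via potassium formyl carboxylate 16 (not isolated), via hydroxy acid 17 (not isolated)
Conditions: NaBH4 (3 equiv), then aq KOH (2.5 equiv), EtOH–THF, 0 °C → rt; 1 M HCl to pH 3, 0 °C, EtOAc extraction; pyridinium p-toluenesulfonate (cat.), CH2Cl2, rt
Reagents that add atoms: potassium hydroxide, [K+].[OH-] (its oxygen enters the carboxyl group of 16 and 17; one carboxyl oxygen leaves again as water on lactonisation)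
Why: Saponification of the acylal-type lactone expels menthol and frees C5 as aldehyde 16, borohydride already present reduces it before C4 can epimerise, the carboxylate resists retro-aldol cleavage, and acidification gives γ-hydroxy acid 17, which can lactonise only through the C5 hydroxyl (five-membered ring; the C7' hydroxyl would need a four-membered one), so C3, C4 and C7' are carried over unchanged while the benzyl ethers prevent quinone methide formation in base.

Step 7
Reactants: 18 the dibenzyl lactone
Product: 19 (3S,4R)-4-(4-hydroxy-3-methoxybenzyl)-3-[(S)-hydroxy(4-hydroxy-3-methoxyphenyl)methyl]dihydrofuran-2(3H)-one (target)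
Conditions: H2 (1 atm), 10% Pd/C, EtOAc, rt, stopped after uptake of two equivalents of H2
Reagents that add atoms: none
Why: Pd-catalysed hydrogenolysis of aryl benzyl ethers in a neutral, non-nucleophilic solvent at 1 atm is far faster than cleavage of a secondary benzylic alcohol, which calls for acid, heat or pressure, so all three stereocentres and the C7' hydroxyl should be retained.

Compound list
1 | furfural | O=Cc1ccco1 | starting material
2 | 2,3,7-trioxabicyclo[2.2.1]hept-5-ene-1-carbaldehyde (furan endoperoxide, racemic, not isolated) | O=CC12OOC(O1)C=C2 | intermediate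
3 | 5-hydroxyfuran-2(5H)-one (racemic hemiacetal) | OC1OC(=O)C=C1 | intermediate
4 | (−)-menthol, (1R,2S,5R)-2-isopropyl-5-methylcyclohexanol | C[C@@H]1CC[C@H]([C@@H](C1)O)C(C)C | starting material
5 | 5-[(1R,2S,5R)-menthyloxy]furan-2(5H)-one, both C5 epimers (not isolated) | C[C@@H]1CC[C@H]([C@@H](C1)OC1OC(=O)C=C1)C(C)C | intermediate
6 | (5R)-5-[(1R,2S,5R)-menthyloxy]furan-2(5H)-one | C[C@@H]1CC[C@H]([C@@H](C1)O[C@@H]1OC(=O)C=C1)C(C)C | intermediate
7 | 4-(benzyloxy)-3-methoxybenzaldehyde | COc1cc(C=O)ccc1OCc1ccccc1 | starting material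
8 | propane-1,3-dithiol | SCCCS | starting material
9 | 2-[4-(benzyloxy)-3-methoxyphenyl]-1,3-dithiane | COc1cc(C2SCCCS2)ccc1OCc1ccccc1 | intermediate
10 | 2-lithio-2-[4-(benzyloxy)-3-methoxyphenyl]-1,3-dithiane (not isolated) | [Li]C1(c2ccc(OCc3ccccc3)c(OC)c2)SCCCS1 | intermediate
11 | lithium enolate of the (4R,5R) 1,4-adduct, dithianyl group on C4 anti to the C5 menthyloxy group (not isolated) | C[C@@H]1CC[C@H]([C@@H](C1)O[C@@H]1OC(O[Li])=C[C@H]1C1(c2ccc(OCc3ccccc3)c(OC)c2)SCCCS1)C(C)C | intermediate
12 | chlorozirconocene enolate of the same (4R,5R) adduct (not isolated) | C[C@@H]1CC[C@H]([C@@H](C1)O[C@@H]1OC([O-])=C[C@H]1C1(c2ccc(OCc3ccccc3)c(OC)c2)SCCCS1)C(C)C.[Cl-].[Zr+4].[CH-]1C=CC=C1.[CH-]1C=CC=C1 | intermediate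
13 | chlorozirconocene (3S,4R,5R,7'S) aldolate (not isolated) | C[C@@H]1CC[C@H]([C@@H](C1)O[C@@H]1OC(=O)[C@H]([C@H]([O-])c2ccc(OCc3ccccc3)c(OC)c2)[C@H]1C1(c2ccc(OCc3ccccc3)c(OC)c2)SCCCS1)C(C)C.[Cl-].[Zr+4].[CH-]1C=CC=C1.[CH-]1C=CC=C1 | intermediate
14 | (3S,4R,5R)-3-{(S)-[4-(benzyloxy)-3-methoxyphenyl](hydroxy)methyl}-4-{2-[4-(benzyloxy)-3-methoxyphenyl]-1,3-dithian-2-yl}-5-[(1R,2S,5R)-menthyloxy]dihydrofuran-2(3H)-one | C[C@@H]1CC[C@H]([C@@H](C1)O[C@@H]1OC(=O)[C@H]([C@H](O)c2ccc(OCc3ccccc3)c(OC)c2)[C@H]1C1(c2ccc(OCc3ccccc3)c(OC)c2)SCCCS1)C(C)C | intermediate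
15 | (3S,4R,5R)-4-[4-(benzyloxy)-3-methoxybenzyl]-3-{(S)-[4-(benzyloxy)-3-methoxyphenyl](hydroxy)methyl}-5-[(1R,2S,5R)-menthyloxy]dihydrofuran-2(3H)-one | C[C@@H]1CC[C@H]([C@@H](C1)O[C@@H]1OC(=O)[C@H]([C@H](O)c2ccc(OCc3ccccc3)c(OC)c2)[C@H]1Cc1ccc(OCc2ccccc2)c(OC)c1)C(C)C | intermediate
16 | potassium (2S,3R)-3-[4-(benzyloxy)-3-methoxybenzyl]-2-{(S)-[4-(benzyloxy)-3-methoxyphenyl](hydroxy)methyl}-4-oxobutanoate (not isolated) | O=C[C@H](Cc1ccc(OCc2ccccc2)c(OC)c1)[C@@H]([C@H](O)c1ccc(OCc2ccccc2)c(OC)c1)C(=O)[O-].[K+] | intermediate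
17 | (2S,3R)-3-[4-(benzyloxy)-3-methoxybenzyl]-2-{(S)-[4-(benzyloxy)-3-methoxyphenyl](hydroxy)methyl}-4-hydroxybutanoic acid (not isolated) | OC[C@H](Cc1ccc(OCc2ccccc2)c(OC)c1)[C@@H]([C@H](O)c1ccc(OCc2ccccc2)c(OC)c1)C(=O)O | intermediate
18 | (3S,4R)-4-[4-(benzyloxy)-3-methoxybenzyl]-3-{(S)-[4-(benzyloxy)-3-methoxyphenyl](hydroxy)methyl}dihydrofuran-2(3H)-one | COc1cc(C[C@H]2COC(=O)[C@@H]2[C@H](O)c2ccc(OCc3ccccc3)c(OC)c2)ccc1OCc1ccccc1 | intermediate
19 | (3S,4R)-4-(4-hydroxy-3-methoxybenzyl)-3-[(S)-hydroxy(4-hydroxy-3-methoxyphenyl)methyl]dihydrofuran-2(3H)-one | COc1cc(C[C@H]2COC(=O)[C@@H]2[C@H](O)c2ccc(O)c(OC)c2)ccc1O | target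

Total step count: 7. Longest linear sequence: 6 (steps 1, 2, 4, 5, 6, 7); step 3 is the short convergent branch.

Steps most likely to fail

Step 4. The weak point is syn/anti discrimination at C7'. The lithium-to-zirconium exchange may be incomplete, or the crowded zirconocene enolate may add too slowly to an electron-rich aldehyde.
- The fallback sets out from lithium enolate 11 and comes back at 14.
- Enolate 11 is treated directly with 7, without zirconium. This should give 14 together with its anti (7'R) aldol epimer F1.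
- The unseparated carbinols are oxidised under Parikh–Doering conditions (SO3·pyridine, DMSO, Et3N, CH2Cl2, 0 °C), which the dithiane tolerates, to the 3-aroyl lactone F2.
- This erases C7', while C3 stays trans to the bulky C4 group under thermodynamic control.
- Chelation-controlled reduction with Zn(BH4)2 (Et2O–THF, −78 → −20 °C) then follows. It is the known syn-selective reduction of α-substituted β-keto esters.
- It should deliver hydride to the ketone face turned away from C4 in the zinc chelate of the two carbonyls and give 14.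

Step 6. Several processes may interfere:
- retro-aldol cleavage or dehydration of the β-hydroxy lactone before the ring opens;
- epimerisation at C4 while C5 is an aldehyde;
- acid-induced ionisation of the electron-rich C7' carbinol during lactonisation.

The fallback sets out from 15 and comes back at 18.
- The C7' hydroxyl is capped first (TBSOTf, 2,6-lutidine, CH2Cl2, 0 °C) to give the C7' silyl ether F3. This cannot undergo retro-aldol cleavage or form a lactol with C5, and it ionises less readily.
- The same KOH/NaBH4 treatment passes through the silylated potassium formyl carboxylate F4.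
- Acidification then gives the silylated hydroxy acid F5, which closes to the silylated lactone F6.
- Bu4NF buffered with AcOH (THF, 0 °C → rt) removes silicon and returns 18.

Step 5. Three processes may interfere:
- incomplete C–S cleavage at the hindered, fully substituted C7;
- competing hydrogenolysis of the C7'–O or benzyl ether bonds on the nickel surface;
- premature opening of the acylal lactone by borohydride or methoxide.

The fallback sets out from 14 and comes back at 15.
- It replaces surface chemistry by a radical chain: Bu3SnH (excess), azobisisobutyronitrile, toluene, reflux.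
- Stannyl radical attack at sulfur releases the aryl- and sulfur-stabilised C7 radical. Hydrogen transfer gives the ring-opened stannyl sulfide F7.
- A second cycle through the benzylic C7 radical gives 15.
- Alcohols, benzyl ethers and the lactone are inert to these neutral conditions.

Further compounds
F1 | step 4 | (3S,4R,5R)-3-{(R)-[4-(benzyloxy)-3-methoxyphenyl](hydroxy)methyl} epimer of 14 (anti aldol) | C[C@@H]1CC[C@H]([C@@H](C1)O[C@@H]1OC(=O)[C@H]([C@@H](O)c2ccc(OCc3ccccc3)c(OC)c2)[C@H]1C1(c2ccc(OCc3ccccc3)c(OC)c2)SCCCS1)C(C)C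
F2 | step 4 | (3S,4R,5R)-3-[4-(benzyloxy)-3-methoxybenzoyl]-4-{2-[4-(benzyloxy)-3-methoxyphenyl]-1,3-dithian-2-yl}-5-[(1R,2S,5R)-menthyloxy]dihydrofuran-2(3H)-one | C[C@@H]1CC[C@H]([C@@H](C1)O[C@@H]1OC(=O)[C@H](C(=O)c2ccc(OCc3ccccc3)c(OC)c2)[C@H]1C1(c2ccc(OCc3ccccc3)c(OC)c2)SCCCS1)C(C)C
F3 | step 6 | C7' O-tert-butyldimethylsilyl ether of 15, (3S,4R,5R,7'S) | C[C@@H]1CC[C@H]([C@@H](C1)O[C@@H]1OC(=O)[C@H]([C@H](O[Si](C)(C)C(C)(C)C)c2ccc(OCc3ccccc3)c(OC)c2)[C@H]1Cc1ccc(OCc2ccccc2)c(OC)c1)C(C)C
F4 | step 6 | C7' O-tert-butyldimethylsilyl ether of potassium formyl carboxylate 16 | O=C[C@H](Cc1ccc(OCc2ccccc2)c(OC)c1)[C@@H]([C@H](O[Si](C)(C)C(C)(C)C)c1ccc(OCc2ccccc2)c(OC)c1)C(=O)[O-].[K+]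
F5 | step 6 | C7' O-tert-butyldimethylsilyl ether of hydroxy acid 17 | OC[C@H](Cc1ccc(OCc2ccccc2)c(OC)c1)[C@@H]([C@H](O[Si](C)(C)C(C)(C)C)c1ccc(OCc2ccccc2)c(OC)c1)C(=O)O
F6 | step 6 | C7' O-tert-butyldimethylsilyl ether of 18, (3S,4R,7'S) | COc1cc(C[C@H]2COC(=O)[C@@H]2[C@H](O[Si](C)(C)C(C)(C)C)c2ccc(OCc3ccccc3)c(OC)c2)ccc1OCc1ccccc1
F7 | step 5 | ring-opened sulfide of 14 bearing H and S(CH2)3SSnBu3 on C7 (C7 epimers) | C[C@@H]1CC[C@H]([C@@H](C1)O[C@@H]1OC(=O)[C@H]([C@H](O)c2ccc(OCc3ccccc3)c(OC)c2)[C@H]1C(SCCCS[Sn](CCCC)(CCCC)CCCC)c1ccc(OCc2ccccc2)c(OC)c1)C(C)C
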